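**Remark on the chemistry (assumption).** The enantioface preference of an AlBr3-activated oxazaborolidine for an α-methylated cyclohexenone cannot be read from the binding model that holds for α-unsubstituted enones. The catalyst from (S)-α,α-diphenylprolinol is written; the equally accessible catalyst from the (R)-amino alcohol takes its place if the adduct proves to be the enantiomer of 8.

## Analysis of the target

The target 24 is a C30H50 hydrocarbon made of two decalins joined by the C11–C12 ethano tether (left half C1–C10, with the exocyclic methylene carbon C17 on C8 and C11 on C9; right half C1'–C10', with C12 on C9'). The left decalin (rings A and B) is trans-fused, carries the 1,1-disubstituted C8=C17 alkene and has three contiguous stereocentres, C5, C9 and C10, in the drimane/labdane arrangement. The right decalin (rings A' and B') is cis-fused: H-5' and the methyl group on the quaternary C10' lie on the same face, and C9' belongs to the tetrasubstituted C8'=C9' alkene. The two groups of stereocentres are separated by a flexible tether and an sp2 carbon, so neither can direct the other and each must be set in the absolute sense on its own. There is no heteroatom and therefore no handle for late corrections; the only sensitive groups are the two alkenes, which migrate or attack each other under protic or Lewis acid, the exocyclic one most easily. The hard points are the quaternary C10' between the gem-dimethyl-bearing ring A' and a tetrasubstituted alkene, the less common cis fusion, and the union of two hindered halves at C12–C9'. The strategy rests on ring B': its six carbons C5'–C10' are a cyclohexene that can be made by adding a diene across the C5'=C10' bond of a cyclohexenone that already is ring A', with the angular methyl and the C4' gem-dimethyl group in place.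

## Retrosynthetic reasoning

The first cut is the C12–C9' bond between an sp3 and an sp2 carbon. It leaves each half with all of its own stereocentres: the left half becomes the primary alkylzinc iodide 23, drawn from iodide 22, and the right half the enol triflate 15. Cutting at the alkene carbon has a second benefit: the ketone behind 15 has its carbonyl between the quaternary C10' and C8', so it enolises in one direction only and the position of the tetrasubstituted alkene is fixed by constitution. The forward Negishi coupling has to join a β-branched primary alkyl group to a tetrasubstituted, neopentyl-flanked alkenyl triflate without touching the exocyclic alkene.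

Iodide 22 is traced by functional-group changes alone to sclareolide 16, which supplies C5, C9 and C10 from the chiral pool and C11 and C12 as its lactone carbons. The path is diol 17, monoacetate 18, exocyclic alkene 20, alcohol 21 and iodide 22. The order is forced: the primary hydroxyl must be masked before the tertiary alcohol is eliminated, and the tertiary oxygen must be gone before C12 is activated, otherwise the C8 oxygen closes a five-membered ether ring onto C12.

Triflate 15 is the O-sulfonylated enolate 14, which is reached regiospecifically by conjugate hydride addition to enone 13. Enone 13 is the oxidation product of allylic alcohol 12, and 12 is the deacetylated form of 11. No carbon–carbon bond is involved here; the oxygen at C9' is moved from the alcohol level to the enolate level.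

In 11, C1' is a methylene. A carbonyl is placed there in retrosynthesis (8), because that carbonyl is what turns the C5'=C10' alkene into a dienophile. It is not removed by a classical Wolff–Kishner reduction in hot alkali: the acetate of 8 would be saponified to a β-hydroxy ketone whose α-carbon C10' is quaternary, and such a compound cannot dehydrate but cleaves easily by retro-aldol reaction at C9'–C10', a bond the key step has just made. The carbonyl is therefore taken off under near-neutral conditions through tosylhydrazone 9 and its hydroboration product 10, and the acetate stays until C1' is a methylene.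

The key disconnection cuts C9'–C10' and C5'–C6' of 8 in a retro-[4+2] sense, giving enone 5 and diene 7. It is made there because the C7'=C8' alkene of 8 sits where a Diels–Alder reaction leaves it, because 5 already holds ring A', the angular methyl and the gem-dimethyl group, and because 7 brings the C8' methyl and an oxygen on C9', the later coupling site. One step yields ring B', two skeletal bonds and both ring-fusion stereocentres. The forward reaction must overcome the low reactivity of a trisubstituted enone with a neopentyl β-carbon, place the oxygenated diene terminus on C10', and select one face of the achiral 5.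

Enone 5 goes back to the keto aldehyde 4, the Michael adduct of enamine 2 and ethyl vinyl ketone 3; 2 is the enamine of isobutyraldehyde 1. Diene 7 is the enol acetate of the extended enol of tiglic aldehyde 6. Both precursors are one or two steps from bulk chemicals, so the risk of the route sits in the cycloaddition.

## Alternatives that were turned down

Alternative 1: The disconnection removes C4'–C5' and C9'–C10' together. Both right-hand rings would form in a cationic bicyclisation of an open-chain precursor that already carries the left half: MeAlCl2 opens a terminal epoxide, the (Z)-C5'=C10' alkene relays the charge and a vinylsilane at C8'=C9' terminates, giving the 3'-hydroxy compound A1.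
- For: both rings, both ring-fusion centres and the tetrasubstituted alkene arise in one step; the absolute configuration flows from a single epoxide, whose enantioselective preparation is routine. On that point it is stronger than step 4, where the facial sense of the catalyst is not secure. No hindered late coupling is needed.
- Against: the precursor needs a Z-trisubstituted alkene and a tetrasubstituted vinylsilane of defined geometry, built in a long acyclic sequence. Z-alkenes cyclise through less favourable transition states and tend to stop early. The 1,1-disubstituted C8=C17 alkene is itself a nucleophile toward the Lewis acid and the cationic intermediates. A1 carries an extra hydroxyl next to the quaternary C4' that costs at least two more steps.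
- Comparison: the chosen route also removes one oxygen (C1'), so it gains nothing there; what it offers is two trivial cycloaddition partners and no acid near the exocyclic alkene.

Alternative 2: The disconnection excises C8' with its methyl. C8'–C9' and C7'–C8' would form when diazoethane A4 adds to the C9' ketone of the cis-hydrindanone A3 under Sc(OTf)3 catalysis and the C7' methylene migrates with loss of N2, giving the cis-decalone A2.
- For: A2 is one enol triflation away from 15; there is no C1' oxygen to remove and no redox adjustment at C9'. After its key step this route is clearly shorter than the five steps from 8 to 15. Migration of the methylene in preference to the quaternary C10' is the normal outcome, and the C8' configuration is irrelevant.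
- Against: the key step creates neither C5' nor C10'. The whole stereochemical problem moves into the synthesis of enantiopure A3, a cis-hydrindanone with angular methyl and gem-dimethyl group for which no entry as short as that to 5 is evident. The A3 carbonyl is neopentyl, so addition is slow. A4 must be generated fresh, is hazardous, and can homologate twice or give epoxide.
- Comparison: the chosen strategy makes ring B' and both stereocentres at once from achiral materials and accepts a longer endgame for it.

Alternative 3: The disconnection forms C1'–C10' while the non-target C3'–C8' bond of a bridged precursor breaks. The potassium alkoxide (KH, 18-crown-6) of the bicyclo[2.2.2]octenyl vinyl carbinol A6 would undergo an anionic oxy-Cope rearrangement to the 3'-oxo compound A5.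
- For: the [3,3] shift is stereospecific through the boat geometry that the bicycle enforces. The quaternary C10', the cis fusion and the C8'=C9' alkene appear in their final places with no selectivity question, which is more certain than the regio- and enantiocontrol demanded of step 4, and no late coupling is needed.
- Against: A6 is a densely substituted bicycle with a tetrasubstituted alkene bridge bearing the tether and the left half, a bridgehead methyl, and a tertiary carbinol that must come from vinyl addition to a ketone between two quaternary carbons, on the face toward the alkene bridge. Its enantioselective construction would take many steps. A5 still has a ketone beside the quaternary C4' to remove in the presence of the exocyclic alkene.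
- Comparison: the chosen route reaches its key step in three steps and keeps the left half out of all strongly basic or acidic operations.

Key step: step 4

## Route

Step 1
Reactants: 1 isobutyraldehyde
Product: 2 1-(2-methylprop-1-en-1-yl)pyrrolidine
Conditions: pyrrolidine, toluene, reflux with azeotropic removal of water; distillation
Reagents that add atoms: pyrrolidine, C1CCNC1
Why: Condensation of an α-branched aldehyde with a secondary amine (Stork enamine formation); removal of water drives it, and the fully substituted β-carbon of the enamine suppresses self-condensation.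

Step 2
Reactants: 2 1-(2-methylprop-1-en-1-yl)pyrrolidine; 3 ethyl vinyl ketone
Product: 5 2,4,4-trimethylcyclohex-2-en-1-one, via keto aldehyde 4 (not isolated)
Conditions: 3, neat, 0 °C → rt; then 6 M HCl, rt → 60 °C
Reagents that add atoms: none
Why: Stork enamine Michael addition to the vinyl ketone and acid hydrolysis give 4, whose only feasible intramolecular aldol condensation (ethyl-side α-carbon onto the aldehyde) closes the six-membered enone; this is a Robinson-type annulation and creates no stereocentre.

Step 3
Reactants: 6 tiglic aldehyde
Product: 7 (1E)-2-methylbuta-1,3-dien-1-yl acetate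
Conditions: isopropenyl acetate, TsOH·H2O (cat.), Cu(OAc)2 (cat., inhibitor), 100 °C with distillation of acetone; fractional distillation
Reagents that add atoms: isopropenyl acetate, CC(=C)OC(C)=O
Why: Acid-catalysed acetyl transfer traps the extended enol of the enal as the dienyl acetate (enol acetylation); only the C4 methyl can give up the proton, so one constitution results. The E isomer (acetoxy trans to the vinyl group) is the one able to reach the s-cis conformation needed in step 4; the Z isomer in the distillate is inert there.

Step 4
Reactants: 5 2,4,4-trimethylcyclohex-2-en-1-one; 7 (1E)-2-methylbuta-1,3-dien-1-yl acetate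
Product: 8 (1R,4aR,8aS)-2,5,5,8a-tetramethyl-8-oxo-1,4,4a,5,6,7,8,8a-octahydronaphthalen-1-yl acetate (cis-fused; acetoxy group cis to C8 and trans to the angular methyl)
Conditions: (S)-3,3-diphenyl-1-(2-methylphenyl)tetrahydro-1H,3H-pyrrolo[1,2-c][1,3,2]oxazaborole (20 mol %), AlBr3 (16 mol %), 7 (3 equiv), CH2Cl2, −40 → 0 °C
Reagents that add atoms: none
Why: The ketone of 5 binds the cationic boron of the AlBr3-activated oxazaborolidine, which lowers the enone LUMO enough for a normal-demand Diels–Alder reaction with the oxygenated diene; the closest known reaction types are the oxazaborolidinium-catalysed [4+2] cycloaddition of cyclic enones and the Lewis-acid-promoted addition of 1-oxygenated dienes to 2-methylcyclohex-2-enones. The addition is concerted but asynchronous: the unsubstituted diene terminus bonds ahead to the β-carbon C5', and the acetoxy-bearing terminus closes onto the α-carbon C10'. Ring B' closes as a six-membered ring by suprafacial [4+2] cycloaddition across the endocyclic C5'=C10' alkene, so H-5' and the C10' methyl must end cis. The absolute configuration of C5' and C10' is set by the catalyst, which must leave open the face of 5 that is Re at C2 and Re at C3. C9' is set by the endo orientation of the ketone (acetoxy cis to C1'), and this centre is erased in step 8, so its configuration does not matter. The step needs the regiochemistry C9'–C10'/C6'–C5': the oxygen donor makes the far terminus of 7 the most nucleophilic, and the neopentyl C5' can accept only the unsubstituted CH2 terminus; both outweigh the weak opposing bias of the diene's 2-methyl group. The slight deficit of AlBr3 relative to the oxazaborolidine keeps free AlBr3, which would catalyse a racemic background reaction, out of the flask.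

Step 5
Reactants: 8 (1R,4aR,8aS)-2,5,5,8a-tetramethyl-8-oxo-1,4,4a,5,6,7,8,8a-octahydronaphthalen-1-yl acetate
Product: 9 (1R,4aR,8aR)-2,5,5,8a-tetramethyl-8-[(E)-2-(4-methylbenzenesulfonyl)hydrazinylidene]-1,4,4a,5,6,7,8,8a-octahydronaphthalen-1-yl acetate
Conditions: TsNHNH2, PPTS (cat.), EtOH, 60 °C
Reagents that add atoms: 4-methylbenzenesulfonohydrazide, Cc1ccc(cc1)S(=O)(=O)NN
Why: Condensation of a ketone with a sulfonyl hydrazide (tosylhydrazone formation); the C1' carbonyl has one quaternary neighbour only, like the bridged ketones that form tosylhydrazones readily, and the weak acid does not ionise the allylic acetate.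

Step 6
Reactants: 9 (1R,4aR,8aR)-2,5,5,8a-tetramethyl-8-[(E)-2-(4-methylbenzenesulfonyl)hydrazinylidene]-1,4,4a,5,6,7,8,8a-octahydronaphthalen-1-yl acetate
Product: 11 (1R,4aR,8aS)-2,5,5,8a-tetramethyl-1,4,4a,5,6,7,8,8a-octahydronaphthalen-1-yl acetate, via hydrazinoborane 10 (not isolated)
Conditions: catecholborane, CHCl3, 0 °C → rt; then NaOAc·3H2O, reflux
Reagents that add atoms: none
Why: Reductive deoxygenation of a tosylhydrazone, a mild variant of the Wolff–Kishner reduction: B–H adds across C=N to give 10, and acetate then triggers loss of sulfinate and of N2, leaving CH2 at C1'. The medium is never strongly basic, so the acetate stays and the C9'–C10' bond is not exposed to retro-aldol cleavage; the isolated trisubstituted alkene is not hydroborated at room temperature.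

Step 7
Reactants: 11 (1R,4aR,8aS)-2,5,5,8a-tetramethyl-1,4,4a,5,6,7,8,8a-octahydronaphthalen-1-yl acetate
Product: 12 (1R,4aR,8aS)-2,5,5,8a-tetramethyl-1,4,4a,5,6,7,8,8a-octahydronaphthalen-1-ol
Conditions: K2CO3 (cat.), MeOH, rt → 40 °C
Reagents that add atoms: none
Why: Base-catalysed transesterification of the acetate; with C1' now a methylene, the liberated alkoxide has no carbonyl toward which it could fragment.

Step 8
Reactants: 12 (1R,4aR,8aS)-2,5,5,8a-tetramethyl-1,4,4a,5,6,7,8,8a-octahydronaphthalen-1-ol
Product: 13 (4aR,8aS)-2,5,5,8a-tetramethyl-4a,5,6,7,8,8a-hexahydronaphthalen-1(4H)-one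
Conditions: Dess–Martin periodinane, CH2Cl2, 0 °C → rt
Reagents that add atoms: none
Why: Dess–Martin oxidation of the secondary allylic alcohol to the conjugated enone; the expendable C9' centre is erased, and neither ring-fusion centre can epimerise because C10' is quaternary and C5' is remote from the carbonyl.

Step 9
Reactants: 13 (4aR,8aS)-2,5,5,8a-tetramethyl-4a,5,6,7,8,8a-hexahydronaphthalen-1(4H)-one
Product: 15 (4aR,8aS)-2,5,5,8a-tetramethyl-3,4,4a,5,6,7,8,8a-octahydronaphthalen-1-yl trifluoromethanesulfonate, via lithium enolate 14 (not isolated)
Conditions: LiBH(sec-Bu)3, THF, −78 °C; then N-(5-chloropyridin-2-yl)bis(trifluoromethanesulfonyl)imide, −78 → 0 °C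
Reagents that add atoms: N-(5-chloropyridin-2-yl)-1,1,1-trifluoro-N-(trifluoromethylsulfonyl)methanesulfonamide, O=S(=O)(N(c1ccc(Cl)cn1)S(=O)(=O)C(F)(F)F)C(F)(F)F
Why: Conjugate hydride addition of the bulky trialkylborohydride to a cyclohexenone with an unsubstituted ring β-carbon and a carbonyl shielded by the quaternary C10' gives enolate 14, and O-sulfonylation (reductive enol triflation) fixes the C8'=C9' alkene. C10' has no hydrogen, so no other enol triflate can form.

Step 10
Reactants: 16 (+)-sclareolide
Product: 17 (1R,2R,4aS,8aS)-1-(2-hydroxyethyl)-2,5,5,8a-tetramethyldecahydronaphthalen-2-ol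
Conditions: LiAlH4, THF, 0 °C → reflux; aqueous NaOH work-up
Reagents that add atoms: none
Why: Hydride reduction of the γ-lactone to the 1,4-diol; no stereocentre is touched.

Step 11
Reactants: 17 (1R,2R,4aS,8aS)-1-(2-hydroxyethyl)-2,5,5,8a-tetramethyldecahydronaphthalen-2-ol
Product: 18 2-[(1R,2R,4aS,8aS)-2-hydroxy-2,5,5,8a-tetramethyldecahydronaphthalen-1-yl]ethyl acetate
Conditions: Ac2O, pyridine, rt
Reagents that add atoms: acetic anhydride, CC(=O)OC(C)=O
Why: Acylation distinguishes the primary from the tertiary hydroxyl on steric grounds; the acetate prevents the C12 oxygen from closing a cyclic ether onto C8 in the next step.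

Step 12
Reactants: 18 2-[(1R,2R,4aS,8aS)-2-hydroxy-2,5,5,8a-tetramethyldecahydronaphthalen-1-yl]ethyl acetate
Product: 20 2-[(1S,4aS,8aS)-5,5,8a-trimethyl-2-methylidenedecahydronaphthalen-1-yl]ethyl acetate, via chlorosulfite 19 (not isolated)
Conditions: SOCl2, pyridine, CH2Cl2, −78 °C
Reagents that add atoms: none
Why: Dehydration of the tertiary alcohol through chlorosulfite 19 (E2-type elimination): the C8–O bond is equatorial, so no ring hydrogen on C7 or C9 is antiperiplanar to it and a hydrogen of the C17 methyl is removed, which should favour the exocyclic alkene at low temperature. Any endocyclic isomer would be removed on AgNO3-impregnated silica.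

Step 13
Reactants: 20 2-[(1S,4aS,8aS)-5,5,8a-trimethyl-2-methylidenedecahydronaphthalen-1-yl]ethyl acetate
Product: 21 2-[(1S,4aS,8aS)-5,5,8a-trimethyl-2-methylidenedecahydronaphthalen-1-yl]ethan-1-ol
Conditions: K2CO3 (cat.), MeOH, rt
Reagents that add atoms: none
Why: Base-catalysed methanolysis of a primary acetate; the exocyclic alkene does not migrate under these mild basic conditions.

Step 14
Reactants: 21 2-[(1S,4aS,8aS)-5,5,8a-trimethyl-2-methylidenedecahydronaphthalen-1-yl]ethan-1-ol
Product: 22 (1S,4aS,8aS)-1-(2-iodoethyl)-5,5,8a-trimethyl-2-methylidenedecahydronaphthalene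
Conditions: PPh3, imidazole, I2 (premixed), CH2Cl2, 0 °C → rt
Reagents that add atoms: iodine, II
Why: Appel-type iodination of the primary alcohol by SN2 displacement of the oxyphosphonium group; premixing PPh3 and I2 leaves no free iodine that could add to the γ,δ-alkene with ring closure by the hydroxyl.

Step 15
Reactants: 22 (1S,4aS,8aS)-1-(2-iodoethyl)-5,5,8a-trimethyl-2-methylidenedecahydronaphthalene; 15 (4aR,8aS)-2,5,5,8a-tetramethyl-3,4,4a,5,6,7,8,8a-octahydronaphthalen-1-yl trifluoromethanesulfonate
Product: 24 target (4aR,8aS)-2,5,5,8a-tetramethyl-1-{2-[(1S,4aS,8aS)-5,5,8a-trimethyl-2-methylidenedecahydronaphthalen-1-yl]ethyl}-3,4,4a,5,6,7,8,8a-octahydronaphthalene, via alkylzinc iodide 23 (not isolated)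
Conditions: Zn dust, LiCl, THF, 40 °C; then 15, Pd(OAc)2 (5 mol %), SPhos (2-dicyclohexylphosphino-2',6'-dimethoxybiphenyl, 10 mol %), THF/NMP, 50 °C
Reagents that add atoms: none
Why: Insertion of LiCl-activated zinc into the primary C–I bond gives 23, and Negishi coupling follows: zerovalent palladium, formed in the flask from Pd(OAc)2 and the bulky biaryl phosphine, inserts into the C–O bond of 15, the alkyl group moves from zinc to palladium and reductive elimination forms C12–C9'. Couplings of primary alkylzinc halides with 2,6,6-trisubstituted cyclohexenyl triflates are the direct model; no stereocentre is formed or disturbed, and the neutral conditions leave both alkenes in place.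

## Compound list

1 | isobutyraldehyde | CC(C)C=O | starting material
2 | 1-(2-methylprop-1-en-1-yl)pyrrolidine | CC(C)=CN1CCCC1 | intermediate
3 | ethyl vinyl ketone (pent-1-en-3-one) | CCC(=O)C=C | starting material
4 | 2,2-dimethyl-5-oxoheptanal | CCC(=O)CCC(C)(C)C=O | intermediate (not isolated)
5 | 2,4,4-trimethylcyclohex-2-en-1-one | CC1=CC(C)(C)CCC1=O | intermediate
6 | tiglic aldehyde, (E)-2-methylbut-2-enal | C/C=C(\C)C=O | starting material
7 | (1E)-2-methylbuta-1,3-dien-1-yl acetate | CC(=O)O/C=C(\C)C=C | intermediate
8 | (1R,4aR,8aS)-2,5,5,8a-tetramethyl-8-oxo-1,4,4a,5,6,7,8,8a-octahydronaphthalen-1-yl acetate | CC(=O)O[C@@H]1C(C)=CC[C@@H]2C(C)(C)CCC(=O)[C@]12C | intermediate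
9 | (1R,4aR,8aR)-2,5,5,8a-tetramethyl-8-[(E)-2-(4-methylbenzenesulfonyl)hydrazinylidene]-1,4,4a,5,6,7,8,8a-octahydronaphthalen-1-yl acetate | CC(=O)O[C@@H]1C(C)=CC[C@@H]2C(C)(C)CC/C(=N\NS(=O)(=O)c3ccc(C)cc3)[C@]12C | intermediate
10 | hydrazinoborane from 9: the C=N bond hydroborated, 1,3,2-benzodioxaborol-2-yl on the nitrogen attached to C8, new C8 centre undefined | CC(=O)O[C@@H]1C(C)=CC[C@@H]2C(C)(C)CCC(N(NS(=O)(=O)c3ccc(C)cc3)B3Oc4ccccc4O3)[C@]12C | intermediate (not isolated)
11 | (1R,4aR,8aS)-2,5,5,8a-tetramethyl-1,4,4a,5,6,7,8,8a-octahydronaphthalen-1-yl acetate | CC(=O)O[C@@H]1C(C)=CC[C@@H]2C(C)(C)CCC[C@]12C | intermediate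
12 | (1R,4aR,8aS)-2,5,5,8a-tetramethyl-1,4,4a,5,6,7,8,8a-octahydronaphthalen-1-ol | O[C@@H]1C(C)=CC[C@@H]2C(C)(C)CCC[C@]12C | intermediate
13 | (4aR,8aS)-2,5,5,8a-tetramethyl-4a,5,6,7,8,8a-hexahydronaphthalen-1(4H)-one | O=C1C(C)=CC[C@@H]2C(C)(C)CCC[C@]12C | intermediate
14 | lithium (4aR,8aS)-2,5,5,8a-tetramethyl-3,4,4a,5,6,7,8,8a-octahydronaphthalen-1-olate | [Li+].[O-]C1=C(C)CC[C@@H]2C(C)(C)CCC[C@]12C | intermediate (not isolated)
15 | (4aR,8aS)-2,5,5,8a-tetramethyl-3,4,4a,5,6,7,8,8a-octahydronaphthalen-1-yl trifluoromethanesulfonate | O=S(=O)(OC1=C(C)CC[C@@H]2C(C)(C)CCC[C@]12C)C(F)(F)F | intermediate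
16 | (+)-sclareolide, (3aR,5aS,9aS,9bR)-3a,6,6,9a-tetramethyldecahydronaphtho[2,1-b]furan-2(1H)-one | C[C@]12CCCC([C@@H]1CC[C@@]3([C@@H]2CC(=O)O3)C)(C)C | starting material
17 | (1R,2R,4aS,8aS)-1-(2-hydroxyethyl)-2,5,5,8a-tetramethyldecahydronaphthalen-2-ol | C[C@]12CCCC([C@@H]1CC[C@@](O)([C@@H]2CCO)C)(C)C | intermediate
18 | 2-[(1R,2R,4aS,8aS)-2-hydroxy-2,5,5,8a-tetramethyldecahydronaphthalen-1-yl]ethyl acetate | C[C@]12CCCC([C@@H]1CC[C@@](O)([C@@H]2CCOC(C)=O)C)(C)C | intermediate
19 | chlorosulfite of 18 at the C8 oxygen (sulfur centre undefined) | C[C@]12CCCC([C@@H]1CC[C@@](OS(Cl)=O)([C@@H]2CCOC(C)=O)C)(C)C | intermediate (not isolated)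
20 | 2-[(1S,4aS,8aS)-5,5,8a-trimethyl-2-methylidenedecahydronaphthalen-1-yl]ethyl acetate | C=C1CC[C@H]2C(C)(C)CCC[C@]2(C)[C@H]1CCOC(C)=O | intermediate
21 | 2-[(1S,4aS,8aS)-5,5,8a-trimethyl-2-methylidenedecahydronaphthalen-1-yl]ethan-1-ol | C=C1CC[C@H]2C(C)(C)CCC[C@]2(C)[C@H]1CCO | intermediate
22 | (1S,4aS,8aS)-1-(2-iodoethyl)-5,5,8a-trimethyl-2-methylidenedecahydronaphthalene | C=C1CC[C@H]2C(C)(C)CCC[C@]2(C)[C@H]1CCI | intermediate
23 | {2-[(1S,4aS,8aS)-5,5,8a-trimethyl-2-methylidenedecahydronaphthalen-1-yl]ethyl}zinc iodide | C=C1CC[C@H]2C(C)(C)CCC[C@]2(C)[C@H]1CC[Zn]I | intermediate (not isolated)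
24 | (4aR,8aS)-2,5,5,8a-tetramethyl-1-{2-[(1S,4aS,8aS)-5,5,8a-trimethyl-2-methylidenedecahydronaphthalen-1-yl]ethyl}-3,4,4a,5,6,7,8,8a-octahydronaphthalene (CNP0151741.1) | C=C1CC[C@H]2C(C)(C)CCC[C@]2(C)[C@H]1CCC1=C(C)CC[C@@H]2C(C)(C)CCC[C@]12C | target

## Step count and least certain steps

Total step count: 15. Longest linear sequence: 9 steps (steps 1, 2, 4, 5, 6, 7, 8, 9, 15, from 1); the left half needs 5 steps from 16 before the coupling.

**Step 4 (key step).** Most likely to go wrong: sluggish cycloaddition, because the dienophile is trisubstituted and its β-carbon is neopentyl, so that Lewis-acid-induced polymerisation of the diene outruns it. Further risks are insufficient or reversed enantioface discrimination, since the α-methyl group removes the usual α-C–H contact with the catalyst, and some erosion of regioselectivity by the 2-methyl group of the diene. Fallback, setting out from 6 and 5 and returning at 12: tiglic aldehyde 6 is deprotonated to its potassium dienolate (KOtBu, THF, −78 °C) and O-acylated with (S)-O-methylmandeloyl chloride to give the chiral dienyl ester (1E)-2-methylbuta-1,3-dien-1-yl (2S)-2-methoxy-2-phenylacetate F1. F1 and 5 are combined under a stronger, achiral aluminium Lewis acid (AlBr3/AlMe3 mixture, toluene/CH2Cl2, −20 °C → rt). The two endo adducts are now diastereomers and are separated by chromatography, so enantiopurity no longer depends on a catalyst; the one with the ring fusion of 8 is the keto mandelate F2. It is carried through the chemistry of steps 5 and 6 (mandelate tosylhydrazone F3, then deoxygenated mandelate F4), and F4 is cleaved with K2CO3 in MeOH to 12. The (R)-acid serves equally if it gives the easier separation.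

**Step 6 (with step 5).** Most likely to go wrong: incomplete condensation at the neopentyl C1' ketone, slow hydride delivery to the hindered C=N bond, or base-induced elimination of the hydrazone to an alkene in the acetate stage. Fallback, setting out from 8 and returning at 11: NaBH4 (MeOH, 0 °C) reduces the C1' ketone to the hydroxy acetate F5 (either carbinol epimer serves); 1,1'-thiocarbonyldiimidazole (DMAP cat., 1,2-dichloroethane, reflux) gives the imidazolyl thiocarbonate F6; Bu3SnH and AIBN in refluxing toluene at high stannane concentration (Barton–McCombie deoxygenation) give 11. C9' is still sp3 at this stage, so the C1' radical has no neighbouring acyl group to migrate.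

**Step 15.** Most likely to go wrong: slow oxidative addition and transmetalation at the tetrasubstituted triflate flanked by the quaternary C10', so that reduction of the triflate, homocoupling of the alkyl group or β-hydride elimination takes over; incomplete zinc insertion is a second source of loss. Fallback, setting out from 22 and 15 and returning at 24: 22 is converted with Mg turnings (THF, rt) into the alkylmagnesium iodide F8, which is added slowly to 15 and Fe(acac)3 (5 mol %) in THF/NMP at −20 → 0 °C. The iron-catalysed Kumada-type coupling of enol triflates with alkyl Grignard reagents is fast, tolerates crowding at the triflate and does not pass through an alkylpalladium species prone to β-hydride loss.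

**Step 9.** Most likely to go wrong: competing 1,2-reduction of the carbonyl, or incomplete O-sulfonylation of the crowded, boron-associated tetrasubstituted enolate. Fallback, setting out from 13 and returning at 15: hydrogenation (H2, Pd/C, palladium on carbon, EtOAc) gives the saturated ketone F7 as a C8' epimer mixture; KN(SiMe3)2 (THF, −78 → 0 °C) and the same pyridyl triflimide give 15. Deprotonation can occur only at C8', so the regiochemistry remains fixed.

## Further compounds

F1 | step 4 | (1E)-2-methylbuta-1,3-dien-1-yl (2S)-2-methoxy-2-phenylacetate | CO[C@@H](c1ccccc1)C(=O)O/C=C(\C)C=C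
F2 | step 4 | (1R,4aR,8aS)-2,5,5,8a-tetramethyl-8-oxo-1,4,4a,5,6,7,8,8a-octahydronaphthalen-1-yl (2S)-2-methoxy-2-phenylacetate | CO[C@@H](c1ccccc1)C(=O)O[C@@H]1C(C)=CC[C@@H]2C(C)(C)CCC(=O)[C@]12C
F3 | step 4 | (1R,4aR,8aR)-2,5,5,8a-tetramethyl-8-[(E)-2-(4-methylbenzenesulfonyl)hydrazinylidene]-1,4,4a,5,6,7,8,8a-octahydronaphthalen-1-yl (2S)-2-methoxy-2-phenylacetate | CO[C@@H](c1ccccc1)C(=O)O[C@@H]1C(C)=CC[C@@H]2C(C)(C)CC/C(=N\NS(=O)(=O)c3ccc(C)cc3)[C@]12C
F4 | step 4 | (1R,4aR,8aS)-2,5,5,8a-tetramethyl-1,4,4a,5,6,7,8,8a-octahydronaphthalen-1-yl (2S)-2-methoxy-2-phenylacetate | CO[C@@H](c1ccccc1)C(=O)O[C@@H]1C(C)=CC[C@@H]2C(C)(C)CCC[C@]12C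
F5 | step 6 | 8-hydroxy-2,5,5,8a-tetramethyl-1,4,4a,5,6,7,8,8a-octahydronaphthalen-1-yl acetate, C1 and ring-fusion configuration as in 8, C8 epimers | CC(=O)O[C@@H]1C(C)=CC[C@@H]2C(C)(C)CCC(O)[C@]12C
F6 | step 6 | 8-[(1H-imidazol-1-ylcarbonothioyl)oxy]-2,5,5,8a-tetramethyl-1,4,4a,5,6,7,8,8a-octahydronaphthalen-1-yl acetate, configuration as in F5 | CC(=O)O[C@@H]1C(C)=CC[C@@H]2C(C)(C)CCC(OC(=S)n3ccnc3)[C@]12C
F7 | step 9 | (4aR,8aS)-2,5,5,8a-tetramethyloctahydronaphthalen-1(2H)-one, C2 epimers | O=C1C(C)CC[C@@H]2C(C)(C)CCC[C@]12C
F8 | step 15 | {2-[(1S,4aS,8aS)-5,5,8a-trimethyl-2-methylidenedecahydronaphthalen-1-yl]ethyl}magnesium iodide | C=C1CC[C@H]2C(C)(C)CCC[C@]2(C)[C@H]1CC[Mg]I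
A1 | alternative 1 | 3'-hydroxy derivative of 24, hydroxyl cis to the C10' methyl | C=C1CC[C@H]2C(C)(C)CCC[C@]2(C)[C@H]1CCC1=C(C)CC[C@@H]2C(C)(C)[C@@H](O)CC[C@]12C
A2 | alternative 2 | (4aR,8aS)-2,5,5,8a-tetramethyloctahydronaphthalen-1(2H)-one, one C2 epimer drawn | O=C1[C@@H](C)CC[C@@H]2C(C)(C)CCC[C@]12C
A3 | alternative 2 | (3aR,7aS)-4,4,7a-trimethyloctahydro-1H-inden-1-one (cis-fused) | O=C1CC[C@@H]2C(C)(C)CCC[C@]12C
A4 | alternative 2 | diazoethane | CC=[N+]=[N-]
A5 | alternative 3 | 3'-oxo derivative of 24 | C=C1CC[C@H]2C(C)(C)CCC[C@]2(C)[C@H]1CCC1=C(C)CC[C@@H]2C(C)(C)C(=O)CC[C@]12C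
A6 | alternative 3 | 2-ethenyl-1,3,3,5-tetramethyl-6-{2-[(1S,4aS,8aS)-5,5,8a-trimethyl-2-methylidenedecahydronaphthalen-1-yl]ethyl}bicyclo[2.2.2]oct-5-en-2-ol, vinyl group on the face of the alkene bridge | C=C[C@]1(O)C(C)(C)[C@H]2CC[C@]1(C)C(CC[C@H]3C(=C)CC[C@H]4C(C)(C)CCC[C@]34C)=C2C
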